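The target is a cis-2,3-diaryl-2,3-dihydrobenzofuran whose ring A carries oxygen at C7a and C6, the phenethyl chain at C4 and the aryl-bearing C3 at C3a, which is the pattern of a folded tetraketide. The plan therefore disconnects C3a–C4. A linear 1,9-diarylnonane-1,3,5,7-tetraone, with the ketone of the C3 aryl group (ring C) at one end and the phenethyl ketone at the other, is folded by mild base; one aldol condensation–aromatisation builds ring A already carrying its C3 aryl ketone, the ortho phenol and the C4 chain. The resulting 2-hydroxybenzophenone is then closed to the benzofuran, hydrogenated from one face (cis) with loss of all benzyl groups, and resolved.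

Key step: step 4

Remark on stereochemistry: the given SMILES corresponds to (2S,3R), in which the aryl groups on C2 and C3 are cis; because a 2-(4-hydroxyphenyl)-2,3-dihydrobenzofuran can epimerise to the trans isomer by ring opening in acid or base, every operation after the ring hydrogenation is kept neutral.

Remark on numbering: salts formed by simple deprotonation of a numbered compound (enolates, polyanions, phenoxides) are treated as that compound and carry no number of their own; atoms of the target are named in benzofuran numbering, atoms of the open chain in nonane numbering.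

Step 1
Reactants: 1 pentane-2,4-dione; 2 methyl 3,5-bis(benzyloxy)benzoate
Product: 3 1-[3,5-bis(benzyloxy)phenyl]hexane-1,3,5-trione
Conditions: 1 (2 equiv), NaH (5 equiv), DME, reflux; then aq. HCl, 0 °C
Reagents that add atoms: none
Why: Claisen-type aroylation of a β-diketone dianion: excess NaH turns 1 into its dianion, whose terminal carbanion is the most nucleophilic site and attacks ester 2, and the excess of 1 suppresses a second aroylation at the far methyl group.

Step 2
Reactants: 4 3-[4-(benzyloxy)phenyl]propanoic acid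
Product: 6 3-[4-(benzyloxy)phenyl]-N-methoxy-N-methylpropanamide, via acyl imidazole 5 (not isolated)
Conditions: CDI (1.1 equiv), CH2Cl2, rt; then MeNH(OMe)·HCl (1.2 equiv), rt
Reagents that add atoms: N,O-dimethylhydroxylamine hydrochloride, CNOC.Cl
Why: Weinreb amide formation through the acyl imidazole 5, a standard carboxyl activation that leaves the benzyl ether untouched and gives an acyl donor that stops at the ketone stage.

Step 3
Reactants: 3 1-[3,5-bis(benzyloxy)phenyl]hexane-1,3,5-trione; 6 3-[4-(benzyloxy)phenyl]-N-methoxy-N-methylpropanamide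
Product: 7 1-[3,5-bis(benzyloxy)phenyl]-9-[4-(benzyloxy)phenyl]nonane-1,3,5,7-tetraone
Conditions: 3 (1.2 equiv), LiN(i-Pr)2 (3.7 equiv), THF, 0 °C; then 6 (1.0 equiv), 0 °C → rt; AcOH quench, −20 °C
Reagents that add atoms: none
Why: Claisen-type terminal acylation of a β-polyketone polyanion: threefold deprotonation of 3 leaves the last-formed terminal carbanion as the most reactive site, it adds to the Weinreb amide 6, and the chelated tetrahedral adduct persists until the cold acidic quench, so neither over-addition nor premature aldol closure should occur.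

Step 4
Reactants: 7 1-[3,5-bis(benzyloxy)phenyl]-9-[4-(benzyloxy)phenyl]nonane-1,3,5,7-tetraone
Product: 9 [3,5-bis(benzyloxy)phenyl]{2,4-dihydroxy-6-[2-(4-benzyloxyphenyl)ethyl]phenyl}methanone, via cyclic aldol adduct 8 (not isolated)
Conditions: aq. K2CO3/KHCO3 buffer (pH ≈ 10), MeOH–THF, N2, 0 °C → rt; then 1 M HCl to pH 3
Reagents that add atoms: none
Why: The buffer deprotonates chain methylene C2 (future C3a), which lies between the aryl ketone C1 and the C3 carbonyl, and this enolate adds to the terminal alkyl ketone C7 (future C4) to give the cyclic aldol 8; E1cB loss of water and enolisation of the C3 and C5 carbonyls (future C7a and C6) then make ring A aromatic. The closest known reaction type is the base-mediated biomimetic aldol cyclisation–aromatisation of 3,5,7-triketones and 1-aryl-1,3,5,7-tetraketones to acylresorcinols. Ring A closes in a 6-(enolendo)-exo-trig mode, forming the C3a–C4 bond. No stereocentre survives, since the two that appear in 8 are erased on aromatisation. The step needs selection between two folds (C2 onto C7 against C6 onto C1) and against O-cyclisation to 4-pyranones: the saturated ketone C7 is more electrophilic and less hindered than the aryl-conjugated C1 carbonyl, the C2 hydrogens are the most acidic, and a basic medium disfavours pyranone formation. The aryl ketone should therefore survive and end up on C3a, next to the new phenol on C7a.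

Step 5
Reactants: 9 [3,5-bis(benzyloxy)phenyl]{2,4-dihydroxy-6-[2-(4-benzyloxyphenyl)ethyl]phenyl}methanone
Product: 10 {4-(benzyloxy)-2-hydroxy-6-[2-(4-benzyloxyphenyl)ethyl]phenyl}[3,5-bis(benzyloxy)phenyl]methanone
Conditions: BnBr (1.05 equiv), K2CO3 (1.1 equiv), acetone, reflux
Reagents that add atoms: benzyl bromide, BrCc1ccccc1
Why: Williamson etherification that is selective for the free para phenol, because the ortho phenol is locked in a hydrogen bond to the ketone, is less acidic and is flanked by the aroyl group, a selectivity well known for 2,4-dihydroxyaryl ketones.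

Step 6
Reactants: 10 {4-(benzyloxy)-2-hydroxy-6-[2-(4-benzyloxyphenyl)ethyl]phenyl}[3,5-bis(benzyloxy)phenyl]methanone; 11 4-(benzyloxy)benzoyl chloride
Product: 12 5-(benzyloxy)-2-[3,5-bis(benzyloxy)benzoyl]-3-{2-[4-(benzyloxy)phenyl]ethyl}phenyl 4-(benzyloxy)benzoate
Conditions: 11 (1.3 equiv), Et3N (2 equiv), DMAP (0.2 equiv), CH2Cl2, 0 °C → rt
Reagents that add atoms: none
Why: DMAP-catalysed O-acylation of the remaining chelated phenol by the acid chloride, which places on the C7a oxygen the ester carbon that becomes C2 together with its 4-(benzyloxy)phenyl group.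

Step 7
Reactants: 12 5-(benzyloxy)-2-[3,5-bis(benzyloxy)benzoyl]-3-{2-[4-(benzyloxy)phenyl]ethyl}phenyl 4-(benzyloxy)benzoate
Product: 13 6-(benzyloxy)-3-[3,5-bis(benzyloxy)phenyl]-2-[4-(benzyloxy)phenyl]-4-{2-[4-(benzyloxy)phenyl]ethyl}-1-benzofuran
Conditions: TiCl3 (4 equiv), Zn dust (8 equiv), DME, reflux; 12 added over 6 h
Reagents that add atoms: none
Why: Intramolecular McMurry-type ketone–ester reductive coupling: low-valent titanium reduces the diaryl ketone to a titanium-bound ketyl that attacks the neighbouring ester carbonyl in a five-membered closure, and double deoxygenation gives the C2=C3 bond, while aryl benzyl ethers are inert to the reagent.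

Step 8
Reactants: 13 6-(benzyloxy)-3-[3,5-bis(benzyloxy)phenyl]-2-[4-(benzyloxy)phenyl]-4-{2-[4-(benzyloxy)phenyl]ethyl}-1-benzofuran
Product: 15 racemic cis-3-(3,5-dihydroxyphenyl)-2-(4-hydroxyphenyl)-4-[2-(4-hydroxyphenyl)ethyl]-2,3-dihydro-1-benzofuran-6-ol, via pentahydroxy benzofuran 14 (not isolated)
Conditions: H2 (5 bar), 10% Pd/C, EtOAc–MeOH (1:1), rt; stopped when H2 uptake ends
Reagents that add atoms: none
Why: Heterogeneous catalytic hydrogenation: after fast hydrogenolysis of the five benzyl ethers, both hydrogens should be delivered to C2 and C3 from the catalyst surface on the same face (syn addition), which fixes the cis relationship of the two aryl groups in racemic form, and the neutral medium avoids cis-to-trans epimerisation.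

Step 9
Reactants: 15 racemic cis-3-(3,5-dihydroxyphenyl)-2-(4-hydroxyphenyl)-4-[2-(4-hydroxyphenyl)ethyl]-2,3-dihydro-1-benzofuran-6-ol
Product: 16 (2S,3R)-3-(3,5-dihydroxyphenyl)-2-(4-hydroxyphenyl)-4-[2-(4-hydroxyphenyl)ethyl]-2,3-dihydro-1-benzofuran-6-ol
Conditions: preparative HPLC, amylose tris(3,5-dimethylphenylcarbamate) stationary phase, n-hexane–EtOH, rt
Reagents that add atoms: none
Why: Direct chromatographic resolution of enantiomers on a polysaccharide chiral stationary phase under neutral conditions, which leaves both stereocentres untouched, the (2S,3R) antipode being assigned by comparison of its ECD spectrum with calculation or by X-ray analysis of a heavy-atom derivative.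

Compound list

1 | pentane-2,4-dione | CC(=O)CC(C)=O | starting material
2 | methyl 3,5-bis(benzyloxy)benzoate | COC(=O)c1cc(OCc2ccccc2)cc(OCc2ccccc2)c1 | starting material
3 | 1-[3,5-bis(benzyloxy)phenyl]hexane-1,3,5-trione | CC(=O)CC(=O)CC(=O)c1cc(OCc2ccccc2)cc(OCc2ccccc2)c1 | intermediate
4 | 3-[4-(benzyloxy)phenyl]propanoic acid | OC(=O)CCc1ccc(OCc2ccccc2)cc1 | starting material
5 | 1-{3-[4-(benzyloxy)phenyl]propanoyl}-1H-imidazole | O=C(CCc1ccc(OCc2ccccc2)cc1)n1ccnc1 | intermediate (not isolated)
6 | 3-[4-(benzyloxy)phenyl]-N-methoxy-N-methylpropanamide | CON(C)C(=O)CCc1ccc(OCc2ccccc2)cc1 | intermediate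
7 | 1-[3,5-bis(benzyloxy)phenyl]-9-[4-(benzyloxy)phenyl]nonane-1,3,5,7-tetraone (key-step precursor; kept cold and used promptly) | O=C(CC(=O)CC(=O)CC(=O)CCc1ccc(OCc2ccccc2)cc1)c1cc(OCc2ccccc2)cc(OCc2ccccc2)c1 | intermediate
8 | 4-[3,5-bis(benzyloxy)benzoyl]-5-{2-[4-(benzyloxy)phenyl]ethyl}-5-hydroxycyclohexane-1,3-dione (mixture of diastereomers) | O=C(c1cc(OCc2ccccc2)cc(OCc2ccccc2)c1)C1C(=O)CC(=O)CC1(O)CCc1ccc(OCc2ccccc2)cc1 | intermediate (not isolated)
9 | [3,5-bis(benzyloxy)phenyl]{2,4-dihydroxy-6-[2-(4-benzyloxyphenyl)ethyl]phenyl}methanone (key-step product) | O=C(c1cc(OCc2ccccc2)cc(OCc2ccccc2)c1)c1c(O)cc(O)cc1CCc1ccc(OCc2ccccc2)cc1 | intermediate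
10 | {4-(benzyloxy)-2-hydroxy-6-[2-(4-benzyloxyphenyl)ethyl]phenyl}[3,5-bis(benzyloxy)phenyl]methanone | O=C(c1cc(OCc2ccccc2)cc(OCc2ccccc2)c1)c1c(O)cc(OCc2ccccc2)cc1CCc1ccc(OCc2ccccc2)cc1 | intermediate
11 | 4-(benzyloxy)benzoyl chloride | O=C(Cl)c1ccc(OCc2ccccc2)cc1 | starting material
12 | 5-(benzyloxy)-2-[3,5-bis(benzyloxy)benzoyl]-3-{2-[4-(benzyloxy)phenyl]ethyl}phenyl 4-(benzyloxy)benzoate | O=C(Oc1cc(OCc2ccccc2)cc(CCc2ccc(OCc3ccccc3)cc2)c1C(=O)c1cc(OCc2ccccc2)cc(OCc2ccccc2)c1)c1ccc(OCc2ccccc2)cc1 | intermediate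
13 | 6-(benzyloxy)-3-[3,5-bis(benzyloxy)phenyl]-2-[4-(benzyloxy)phenyl]-4-{2-[4-(benzyloxy)phenyl]ethyl}-1-benzofuran | C(Cc1cc(OCc2ccccc2)cc2oc(-c3ccc(OCc4ccccc4)cc3)c(-c3cc(OCc4ccccc4)cc(OCc4ccccc4)c3)c12)c1ccc(OCc2ccccc2)cc1 | intermediate
14 | 3-(3,5-dihydroxyphenyl)-2-(4-hydroxyphenyl)-4-[2-(4-hydroxyphenyl)ethyl]-1-benzofuran-6-ol | Oc1ccc(CCc2cc(O)cc3oc(-c4ccc(O)cc4)c(-c4cc(O)cc(O)c4)c23)cc1 | intermediate (not isolated)
15 | racemic cis-3-(3,5-dihydroxyphenyl)-2-(4-hydroxyphenyl)-4-[2-(4-hydroxyphenyl)ethyl]-2,3-dihydro-1-benzofuran-6-ol (1:1 mixture of the (2S,3R) and (2R,3S) enantiomers, written as both) | Oc1ccc(CCc2cc(O)cc3c2[C@@H](c2cc(O)cc(O)c2)[C@@H](c2ccc(O)cc2)O3)cc1.Oc1ccc(CCc2cc(O)cc3c2[C@H](c2cc(O)cc(O)c2)[C@H](c2ccc(O)cc2)O3)cc1 | intermediate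
16 | (2S,3R)-3-(3,5-dihydroxyphenyl)-2-(4-hydroxyphenyl)-4-[2-(4-hydroxyphenyl)ethyl]-2,3-dihydro-1-benzofuran-6-ol | Oc1ccc(CCc2cc(O)cc3c2[C@@H](c2cc(O)cc(O)c2)[C@@H](c2ccc(O)cc2)O3)cc1 | target

Total step count: 9. Longest linear sequence: 8 steps (steps 1, 3, 4, 5, 6, 7, 8, 9); step 2 is a one-step side branch.

Steps most likely to fail

1. Step 4 (key step). The chain may close through the other aldol fold (chain carbon C6 onto the aryl ketone), cyclise through oxygen to 4-pyranones, or fragment by retro-Claisen cleavage. The fallback takes ring A preformed and installs the ketone by aryl-metal chemistry; it sets out from ester 2 and comes back to the route at 10, so steps 3 to 5 are bypassed. Commercial dihydroresveratrol (5-[2-(4-hydroxyphenyl)ethyl]benzene-1,3-diol) would be perbenzylated (BnBr, K2CO3, DMF) to 1,3-bis(benzyloxy)-5-{2-[4-(benzyloxy)phenyl]ethyl}benzene F1. NBS (1 equiv, MeCN, 0 °C) should brominate the most electron-rich ring ortho to the chain and para to a benzyloxy group, giving 1,5-bis(benzyloxy)-2-bromo-3-{2-[4-(benzyloxy)phenyl]ethyl}benzene F2. Bromine–lithium exchange (n-BuLi, THF, −78 °C) would give {2,4-bis(benzyloxy)-6-[2-(4-benzyloxyphenyl)ethyl]phenyl}lithium F3, which is added to ester 2. The doubly ortho-substituted ketone should resist a second addition, so {2,4-bis(benzyloxy)-6-[2-(4-benzyloxyphenyl)ethyl]phenyl}[3,5-bis(benzyloxy)phenyl]methanone F4 is expected. MgBr2·OEt2 (toluene–Et2O, reflux) would then remove only the benzyl group ortho to the carbonyl through chelation and deliver 10.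

2. Step 3. Proton transfer from the amide to the trianion, attack of the polyanion at the N–OMe group, or incomplete formation of the poorly soluble trilithio salt would each return unchanged 3. The fallback moves the chain-forming bond one carbonyl inward (C4–C5 in place of C6–C7); it sets out from 2 and 6 and comes back at 7. Ester 2 would be condensed with acetone (NaH, THF, reflux) to 1-[3,5-bis(benzyloxy)phenyl]butane-1,3-dione F5. Amide 6 would be treated with the lithium enolate of methyl acetate (LiN(i-Pr)2, THF, −78 °C) to give methyl 5-[4-(benzyloxy)phenyl]-3-oxopentanoate F6. The dilithio derivative of F5 (LiN(i-Pr)2, 2.2 equiv, THF, 0 °C), used in excess, would then be acylated at its terminal carbanion by the preformed lithium enolate of F6 to give 7 after a cold acidic quench.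

3. Step 8. Saturation of the hindered tetrasubstituted C2=C3 bond may be slow or incomplete, the benzylic C2–O bond of the product may be opened by hydrogenolysis, and half of the material is lost in the resolution that follows. The fallback builds the cis ring directly and enantioselectively by carbene C–H insertion; it sets out from 10 and comes back at 16, so steps 6 to 9 are bypassed. Phenol 10 would be alkylated with 4-(benzyloxy)benzyl chloride (K2CO3, DMF, 60 °C) to {4-(benzyloxy)-2-{[4-(benzyloxy)phenyl]methoxy}-6-[2-(4-benzyloxyphenyl)ethyl]phenyl}[3,5-bis(benzyloxy)phenyl]methanone F7. Hydrazine hydrate (n-BuOH, cat. AcOH, reflux) would give its hydrazone F8. Oxidation with MnO2 (CH2Cl2, 0 °C) would give the diaryldiazomethane F9. With Rh2(PTAD)4, used as whichever enantiomer delivers (2S,3R), F9 should insert into the ether-activated benzylic O–CH2 group to give (2S,3R)-6-(benzyloxy)-3-[3,5-bis(benzyloxy)phenyl]-2-[4-(benzyloxy)phenyl]-4-{2-[4-(benzyloxy)phenyl]ethyl}-2,3-dihydro-1-benzofuran F10 as the cis isomer. Mild hydrogenolysis (H2 1 atm, 10% Pd/C, EtOAc, rt) would then give 16.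

Further compounds

F1 | step 4 | 1,3-bis(benzyloxy)-5-{2-[4-(benzyloxy)phenyl]ethyl}benzene | C(Cc1cc(OCc2ccccc2)cc(OCc2ccccc2)c1)c1ccc(OCc2ccccc2)cc1
F2 | step 4 | 1,5-bis(benzyloxy)-2-bromo-3-{2-[4-(benzyloxy)phenyl]ethyl}benzene | Brc1c(OCc2ccccc2)cc(OCc2ccccc2)cc1CCc1ccc(OCc2ccccc2)cc1
F3 | step 4 | {2,4-bis(benzyloxy)-6-[2-(4-benzyloxyphenyl)ethyl]phenyl}lithium | [Li]c1c(OCc2ccccc2)cc(OCc2ccccc2)cc1CCc1ccc(OCc2ccccc2)cc1
F4 | step 4 | {2,4-bis(benzyloxy)-6-[2-(4-benzyloxyphenyl)ethyl]phenyl}[3,5-bis(benzyloxy)phenyl]methanone | O=C(c1cc(OCc2ccccc2)cc(OCc2ccccc2)c1)c1c(OCc2ccccc2)cc(OCc2ccccc2)cc1CCc1ccc(OCc2ccccc2)cc1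
F5 | step 3 | 1-[3,5-bis(benzyloxy)phenyl]butane-1,3-dione | CC(=O)CC(=O)c1cc(OCc2ccccc2)cc(OCc2ccccc2)c1
F6 | step 3 | methyl 5-[4-(benzyloxy)phenyl]-3-oxopentanoate | COC(=O)CC(=O)CCc1ccc(OCc2ccccc2)cc1
F7 | step 8 | {4-(benzyloxy)-2-{[4-(benzyloxy)phenyl]methoxy}-6-[2-(4-benzyloxyphenyl)ethyl]phenyl}[3,5-bis(benzyloxy)phenyl]methanone | O=C(c1cc(OCc2ccccc2)cc(OCc2ccccc2)c1)c1c(OCc2ccc(OCc3ccccc3)cc2)cc(OCc2ccccc2)cc1CCc1ccc(OCc2ccccc2)cc1
F8 | step 8 | hydrazone of F7 | NN=C(c1cc(OCc2ccccc2)cc(OCc2ccccc2)c1)c1c(OCc2ccc(OCc3ccccc3)cc2)cc(OCc2ccccc2)cc1CCc1ccc(OCc2ccccc2)cc1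
F9 | step 8 | diaryldiazomethane from F8 | [N-]=[N+]=C(c1cc(OCc2ccccc2)cc(OCc2ccccc2)c1)c1c(OCc2ccc(OCc3ccccc3)cc2)cc(OCc2ccccc2)cc1CCc1ccc(OCc2ccccc2)cc1
F10 | step 8 | (2S,3R)-6-(benzyloxy)-3-[3,5-bis(benzyloxy)phenyl]-2-[4-(benzyloxy)phenyl]-4-{2-[4-(benzyloxy)phenyl]ethyl}-2,3-dihydro-1-benzofuran | C(Cc1cc(OCc2ccccc2)cc2c1[C@@H](c1cc(OCc3ccccc3)cc(OCc3ccccc3)c1)[C@@H](c1ccc(OCc3ccccc3)cc1)O2)c1ccc(OCc2ccccc2)cc1
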